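The pyranone (δ-lactone) ring is closed at the C3–C4 bond, one oxidation level up, as the enol-lactone C3=C4 of an isocoumarin. The key step exploits that C3 bears the lactone oxygen O2, which is acylated by C1, and that C4 is benzylic. C3 therefore enters as the acyl carbon of a mixed anhydride and C4 as a phosphorus ylide. One pot joins the aromatic and aliphatic halves and closes the ring by intramolecular Wittig olefination. The precursor is the open-chain mixed anhydride of a (2-carboxybenzyl)phosphonium salt with the side-chain acid. Catalytic asymmetric hydrogenation of C3=C4 then sets C3, and one BBr3 dealkylation frees both phenols and the acid.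

Key step: step 7

Remark: the target is read as (3R) at the lactone carbon and (S) at the side-chain carbinol. The antipode of the hydrogenation catalyst that delivers 3R is assumed to be assigned on a simple 3-alkylisocoumarin model.

Step 1
Reactants: 1 2,5-dimethoxybenzyl alcohol
Product: 4 4,7-dimethoxyphthalide, via dilithio species 2 (not isolated), via hydroxy acid 3 (not isolated)
Conditions: n-BuLi (2.2 equiv), TMEDA, Et2O–hexane, 0 °C → rt; CO2, −78 °C → rt; 2 M HCl
Reagents that add atoms: carbon dioxide O=C=O
Why: Directed ortho-metalation, in which the lithium alkoxide and the 5-methoxy group together direct lithiation to the ring position between them, followed by carboxylation and acid-induced lactonisation.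

Step 2
Reactants: 4 4,7-dimethoxyphthalide
Product: 5 [(2-carboxy-3,6-dimethoxyphenyl)methyl]triphenylphosphonium bromide
Conditions: Ph3P·HBr (1.05 equiv), neat melt, 150–160 °C, 1–2 h; trituration with acetone/Et2O
Reagents that add atoms: triphenylphosphine hydrobromide [Br-].c1ccc([PH+](c2ccccc2)c2ccccc2)cc1
Why: Acid-promoted opening of the lactone at its benzylic carbon (activated by the ortho-methoxy group) by triphenylphosphine, the known conversion of phthalides into (2-carboxybenzyl)phosphonium salts, with only stoichiometric HBr so that the aryl methyl ethers should survive.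

Step 3
Reactants: 6 (S)-propylene oxide; 7 but-3-enylmagnesium bromide
Product: 8 (2S)-hept-6-en-2-ol
Conditions: CuI (10 mol %), THF, −30 → 0 °C; aq. NH4Cl
Reagents that add atoms: none
Why: Copper-catalysed SN2 opening of the epoxide at its unsubstituted carbon, which does not involve the stereocentre, so the (S) configuration of the side-chain carbinol comes from the chiral pool.

Step 4
Reactants: 8 (2S)-hept-6-en-2-ol; 9 4-tert-butoxy-4-oxobutanoic acid (mono-tert-butyl succinate)
Product: 10 tert-butyl (2S)-hept-6-en-2-yl butanedioate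
Conditions: DCC (1.1 equiv), DMAP (10 mol %), CH2Cl2, 0 °C → rt
Reagents that add atoms: none
Why: Steglich esterification, in which the carbinol C–O bond is not broken, so the (S) centre is retained.

Step 5
Reactants: 10 tert-butyl (2S)-hept-6-en-2-yl butanedioate
Product: 11 (5S)-5-[(4-tert-butoxy-4-oxobutanoyl)oxy]hexanoic acid
Conditions: RuCl3·xH2O (2 mol %), NaIO4 (4.1 equiv), EtOAc/MeCN/H2O, rt
Reagents that add atoms: sodium periodate [Na+].[O-]I(=O)(=O)=O; water O
Why: Ruthenium tetroxide oxidative cleavage of the terminal alkene to the carboxylic acid one carbon shorter, to which both esters and the acylated carbinol centre are inert.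

Step 6
Reactants: 11 (5S)-5-[(4-tert-butoxy-4-oxobutanoyl)oxy]hexanoic acid
Product: 12 tert-butyl (2S)-6-chloro-6-oxohexan-2-yl butanedioate
Conditions: 1-chloro-N,N,2-trimethylprop-1-en-1-amine (1.1 equiv), CH2Cl2, 0 °C → rt; used crude
Reagents that add atoms: 1-chloro-N,N,2-trimethylprop-1-en-1-amine CC(C)=C(Cl)N(C)C
Why: Neutral acid-chloride formation with an α-chloroenamine, which releases no free HCl and therefore spares the tert-butyl ester.

Step 7
Reactants: 12 tert-butyl (2S)-6-chloro-6-oxohexan-2-yl butanedioate; 5 [(2-carboxy-3,6-dimethoxyphenyl)methyl]triphenylphosphonium bromide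
Product: 15 tert-butyl (2S)-5-(5,8-dimethoxy-1-oxo-1H-isochromen-3-yl)pentan-2-yl butanedioate, via mixed anhydride 13 (not isolated), via phosphorus ylide 14 (not isolated)
Conditions: 5, Et3N (1.1 equiv), CH2Cl2, 0 °C; 12; then Et3N (2.5 equiv), toluene, 90 °C
Reagents that add atoms: none
Why: The carboxylate of 5 is O-acylated by 12 to the mixed anhydride 13, further Et3N deprotonates the benzylic phosphonium to the ylide 14, whose carbon (C4) adds to the neighbouring anhydride carbonyl (C3), and [2+2] cycloreversion expels Ph3P=O and leaves the ring C3=C4 bond. This is an intramolecular Wittig olefination of an acyloxy carbonyl, the reaction type used to make benzofurans, indoles and isocoumarins from ortho-functionalised benzylphosphonium salts and acid chlorides. The pyranone ring closes by 6-exo-trig addition of C4 to the C3 carbonyl, and the endocyclic double bond can have only one geometry. No stereocentre is formed, and the (S) carbinol centre of the side chain is remote, not enolisable and untouched. The step needs chemoselectivity for the anhydride carbonyl C3 over C1 and over the two alkyl ester carbonyls: attack at C1 would need a four-membered ring, the 2,6-disubstituted aroyl carbonyl is shielded as in a Yamaguchi anhydride, and plain esters are far less electrophilic than an anhydride. O-acylation before ylide formation is secured by adding 12 to the carboxylate at 0 °C and heating with excess base only afterwards.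

Step 8
Reactants: 15 tert-butyl (2S)-5-(5,8-dimethoxy-1-oxo-1H-isochromen-3-yl)pentan-2-yl butanedioate
Product: 16 tert-butyl (2S)-5-[(3R)-5,8-dimethoxy-1-oxo-3,4-dihydro-1H-isochromen-3-yl]pentan-2-yl butanedioate
Conditions: chiral Ru–NHC–diamine catalyst (from [Ru(cod)(2-methylallyl)2], SINpEt·HBF4, KOtBu, DPEN; antipode giving 3R; 5 mol %), H2 (50 bar), toluene, 25 °C
Reagents that add atoms: none
Why: Enantioselective hydrogenation of the isocoumarin enol-lactone C3=C4, in which the chiral Ru–NHC–diamine complex delivers H2 to one face of C3 under catalyst control (the remote side-chain centre exerts none), so the catalyst antipode is chosen to give 3R.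

Step 9
Reactants: 16 tert-butyl (2S)-5-[(3R)-5,8-dimethoxy-1-oxo-3,4-dihydro-1H-isochromen-3-yl]pentan-2-yl butanedioate
Product: 17 Aspergimarin B
Conditions: BBr3 (6 equiv), CH2Cl2, −78 → 0 °C; H2O, then pH 3
Reagents that add atoms: none
Why: Lewis-acid dealkylation, in which bromide attacks the methyl groups of the boron-complexed aryl ethers (SN2) and the tert-butyl ester ionises, whereas the secondary alkyl C–O bonds of the lactone and the succinate should react much more slowly at or below 0 °C, so both esters and both stereocentres are kept.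

Compound list
1 | 2,5-dimethoxybenzyl alcohol | COc1ccc(OC)c(CO)c1 | starting material
2 | lithium (2-lithio-3,6-dimethoxyphenyl)methanolate (dilithio species) | [Li]OCc1c([Li])c(OC)ccc1OC | intermediate
3 | 2-(hydroxymethyl)-3,6-dimethoxybenzoic acid (hydroxy acid) | COc1ccc(OC)c(C(=O)O)c1CO | intermediate
4 | 4,7-dimethoxy-2-benzofuran-1(3H)-one (4,7-dimethoxyphthalide) | COc1ccc(OC)c2c1COC2=O | intermediate
5 | [(2-carboxy-3,6-dimethoxyphenyl)methyl]triphenylphosphonium bromide | COc1ccc(OC)c(C(=O)O)c1C[P+](c1ccccc1)(c1ccccc1)c1ccccc1.[Br-] | intermediate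
6 | (S)-propylene oxide [(2S)-2-methyloxirane] | C[C@H]1CO1 | starting material
7 | but-3-enylmagnesium bromide | C=CCC[Mg]Br | starting material
8 | (2S)-hept-6-en-2-ol | C[C@H](O)CCCC=C | intermediate
9 | 4-tert-butoxy-4-oxobutanoic acid (mono-tert-butyl succinate) | CC(C)(C)OC(=O)CCC(=O)O | starting material
10 | tert-butyl (2S)-hept-6-en-2-yl butanedioate | C[C@@H](CCCC=C)OC(=O)CCC(=O)OC(C)(C)C | intermediate
11 | (5S)-5-[(4-tert-butoxy-4-oxobutanoyl)oxy]hexanoic acid | C[C@@H](CCCC(=O)O)OC(=O)CCC(=O)OC(C)(C)C | intermediate
12 | tert-butyl (2S)-6-chloro-6-oxohexan-2-yl butanedioate | C[C@@H](CCCC(=O)Cl)OC(=O)CCC(=O)OC(C)(C)C | intermediate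
13 | mixed anhydride of 5 with acid 11 (phosphonium bromide) | C[C@@H](CCCC(=O)OC(=O)c1c(OC)ccc(OC)c1C[P+](c1ccccc1)(c1ccccc1)c1ccccc1)OC(=O)CCC(=O)OC(C)(C)C.[Br-] | intermediate
14 | phosphorus ylide of the mixed anhydride | C[C@@H](CCCC(=O)OC(=O)c1c(OC)ccc(OC)c1C=P(c1ccccc1)(c1ccccc1)c1ccccc1)OC(=O)CCC(=O)OC(C)(C)C | intermediate
15 | tert-butyl (2S)-5-(5,8-dimethoxy-1-oxo-1H-isochromen-3-yl)pentan-2-yl butanedioate | C[C@@H](CCCC1=Cc2c(OC)ccc(OC)c2C(=O)O1)OC(=O)CCC(=O)OC(C)(C)C | intermediate
16 | tert-butyl (2S)-5-[(3R)-5,8-dimethoxy-1-oxo-3,4-dihydro-1H-isochromen-3-yl]pentan-2-yl butanedioate | C[C@@H](CCC[C@@H]1Cc2c(OC)ccc(OC)c2C(=O)O1)OC(=O)CCC(=O)OC(C)(C)C | intermediate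
17 | Aspergimarin B, 4-{[(2S)-5-[(3R)-5,8-dihydroxy-1-oxo-3,4-dihydro-1H-isochromen-3-yl]pentan-2-yl]oxy}-4-oxobutanoic acid | C[C@@H](CCC[C@@H]1Cc2c(O)ccc(O)c2C(=O)O1)OC(=O)CCC(=O)O | target

Total step count: 9. Longest linear sequence: 7 steps (steps 3, 4, 5, 6, 7, 8, 9, from (S)-propylene oxide); steps 1 and 2 form the aromatic branch that joins at step 7.

Steps most likely to fail

1. Step 8. Hydrogen delivery to the C3=C4 bond, flanked by the peri 5-methoxy group and carrying a long functionalised chain, may be slow or poorly face-selective. Fallback, setting out from 10 and coming back at 16: epoxidation of 10 (mCPBA, CH2Cl2, 0 °C) should give tert-butyl (2S)-5-(oxiran-2-yl)pentan-2-yl butanedioate F1 as both oxirane epimers. Hydrolytic kinetic resolution (chiral (salen)Co(III)–OAc, the antipode that spares the (R)-oxirane, 0.55 equiv H2O) should leave tert-butyl (2S)-5-[(2R)-oxiran-2-yl]pentan-2-yl butanedioate F2 and turn the other epimer into tert-butyl (2S,6S)-6,7-dihydroxyheptan-2-yl butanedioate F3, which is removed. Carboxylate-directed Pd(II) ortho-C–H alkylation of commercial 2,5-dimethoxybenzoic acid with F2 (Pd(OAc)2, mono-N-protected amino acid ligand, KOAc, HFIP, 75 °C) then opens the epoxide at CH2 with retention at the carbinol carbon and lactonises to 16. Here C3 is set by the resolution and the ring is closed at oxygen.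

2. Step 7. O-acylation may lose to ketene formation from 12, to anhydride scrambling, or to reversion of the phosphonium carboxylate to phthalide 4 by internal displacement of PPh3. The hindered ylide may also add too slowly. Fallback, setting out from 10 and 5 and coming back at 15: ozonolysis of 10 (O3, CH2Cl2, −78 °C; PPh3) should give tert-butyl (2S)-6-oxohexan-2-yl butanedioate F4. Intermolecular Wittig olefination of F4 with the ylide-carboxylate from 5 (LiHMDS, 2 equiv, THF, −78 °C → rt) should give 2-[(1E,6S)-6-[(4-tert-butoxy-4-oxobutanoyl)oxy]hept-1-en-1-yl]-3,6-dimethoxybenzoic acid F5 (E/Z mixture expected). Pd(II)-catalysed oxidative Wacker-type 6-endo lactonisation (PdCl2(MeCN)2 cat., benzoquinone, Na2CO3, THF) then gives 15. The C3=C4 bond is made before the ring, which closes at oxygen.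

3. Step 9. Boron tribromide may over-cleave the secondary alkyl C–O bonds of the lactone or the succinate, or the tert-butyl cation may alkylate the ring. Fallback, setting out from 16 and coming back at 17: oxidative demethylation (ceric ammonium nitrate, MeCN/H2O, 0 °C) should give tert-butyl (2S)-5-[(3R)-1,5,8-trioxo-3,4,5,8-tetrahydro-1H-isochromen-3-yl]pentan-2-yl butanedioate F6. Immediate reduction (Na2S2O4, EtOAc/H2O) should give tert-butyl (2S)-5-[(3R)-5,8-dihydroxy-1-oxo-3,4-dihydro-1H-isochromen-3-yl]pentan-2-yl butanedioate F7. Cleavage of the tert-butyl ester (TFA/CH2Cl2, Et3SiH, rt) then gives 17.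

Further compounds
F1 | step 8 | tert-butyl (2S)-5-(oxiran-2-yl)pentan-2-yl butanedioate (both oxirane epimers) | C[C@@H](CCCC1CO1)OC(=O)CCC(=O)OC(C)(C)C
F2 | step 8 | tert-butyl (2S)-5-[(2R)-oxiran-2-yl]pentan-2-yl butanedioate | C[C@@H](CCC[C@@H]1CO1)OC(=O)CCC(=O)OC(C)(C)C
F3 | step 8 | tert-butyl (2S,6S)-6,7-dihydroxyheptan-2-yl butanedioate | C[C@@H](CCC[C@H](O)CO)OC(=O)CCC(=O)OC(C)(C)C
F4 | step 7 | tert-butyl (2S)-6-oxohexan-2-yl butanedioate | C[C@@H](CCCC=O)OC(=O)CCC(=O)OC(C)(C)C
F5 | step 7 | 2-[(1E,6S)-6-[(4-tert-butoxy-4-oxobutanoyl)oxy]hept-1-en-1-yl]-3,6-dimethoxybenzoic acid | C[C@@H](CCC/C=C/c1c(OC)ccc(OC)c1C(=O)O)OC(=O)CCC(=O)OC(C)(C)C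
F6 | step 9 | tert-butyl (2S)-5-[(3R)-1,5,8-trioxo-3,4,5,8-tetrahydro-1H-isochromen-3-yl]pentan-2-yl butanedioate | C[C@@H](CCC[C@@H]1CC2=C(C(=O)O1)C(=O)C=CC2=O)OC(=O)CCC(=O)OC(C)(C)C
F7 | step 9 | tert-butyl (2S)-5-[(3R)-5,8-dihydroxy-1-oxo-3,4-dihydro-1H-isochromen-3-yl]pentan-2-yl butanedioate | C[C@@H](CCC[C@@H]1Cc2c(O)ccc(O)c2C(=O)O1)OC(=O)CCC(=O)OC(C)(C)C
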